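The earlier runs and the new flask were generated by integration for substances that don't exist.

The amounts to start from: at 20.0 min the grey run holds 12.0% of product, both hands together, and the flask you are asked about follows that same recipe further.

| flask | left-handed substrate | right-handed substrate | gas | free catalyst | racemization catalyst | remark | time |
|---|---|---|---|---|---|---|---|
| grey | 0.050 M | 0.050 M | 4.6 mM (held) | 1 mM | 3.6 mM | the very flask that is asked about, followed so far |  |
| teal | 0.050 M | 0.050 M | 4.6 mM (held) | 0.67 mM | 3.6 mM | run made earlier |  |
| flask | 0.050 M | 0.050 M | 4.6 mM (held) | 1.0 mM | 3.6 mM |  | 1.5 h |

- grey (time / min: right-handed product / %, left-handed product / %): 4.00: 1, 1; 8.00: 1, 4; 10.0: 3, 6; 15.0: 1, 6; 20.0: 4, 8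
- teal (time / min: right-handed product / %, left-handed product / %): 5.00: 0, 2; 10.0: 1, 3; 20.0: 1, 9; 30.0: 5, 11; 60.0: 10, 22

(scatter of a reading: 1.5 percentage points)

- amount of right-handed product in percent of the left-handed substrate and right-handed substrate together charged, at 10 min, 30 min and 1.5 h

- free catalyst is single-handed; left-handed substrate and right-handed substrate are mirror images of each other, charged as a racemate, each of them at the stated concentration
- at the start none of the gas is in solution

I would split the problem into a total and a share. Teal's last two readings stand well above the scatter, and together they give 31.3%. Call this the right-handed share, right-handed product over both products together.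

Next comes the total. Grey's 12.0% in 20.0 min is a straight-line rate of 0.00600 min⁻¹, as a fraction of the charge. Multiplying rate, share and time gives my right-handed product in the flask: 1.88% at 10 min, 5.63% at 30 min and 16.9% at 1.5 h.

The weak link is the last of these. Its total of 54.0% lies beyond teal's top reading of 32.0%, so teal's readings do not test the straight line that far. If the rate sank in proportion to substrate, an exponential approach would give 13.1%. But teal reached 16.0% in its first 30.0 min and added 16 percentage points in the next 30.0 min, which shows no bend within the scatter. I therefore keep 16.9%, with that lower figure as the bottom edge.

The forecast says 2%, 7% and 19%, the last above my 16.9%: “Substrate depletion slows the total rate”, it writes, while it expects falling left-handed substrate to shift the share toward right-handed product.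

The flask gives 1.76%, 5.68% and 16.3%, and the forecast held within its margin.

    reagent + free catalyst + left-handed substrate → free catalyst + left-handed product (k = 140 M⁻² s⁻¹)
    reagent + free catalyst + right-handed substrate → free catalyst + right-handed product (k = 61.0 M⁻² s⁻¹)
    left-handed substrate + racemization catalyst ⇌ right-handed substrate + racemization catalyst, rate k3*[racemization catalyst]*[left-handed substrate] forward; the back reaction follows from the equilibrium constant (k = 1.70 M⁻¹ s⁻¹)
    gas ⇌ reagent, rate k4*(csat - [reagent]) (kL = 0.00320 s⁻¹)

At 1.5 h the step to left-handed product uses left-handed substrate in this flask at 0.042 of the forward racemization rate, and the two substrates stand at 23.2% and 23.5%. At that time the left-handed and right-handed steps use reagent in the ratio 2.3, the selectivity factor here, and the right-handed share of this flask is 30.5% against the 31.3% carried. At 15.0 h the substrates stand at 0% and 0%; the carried share then gives 31.3%, and the flask holds 30.6% of right-handed product.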